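**Retrosynthetic overview**
- The aryl ketone comes from addition of a 2,5-dioxygenated aryllithium to a morpholine amide; MOM and silyl groups come off last.
- The oxepine acid comes from hydroxide cleavage (Haller–Bauer type) of a 6-oxabicyclo[3.2.1]oct-2-en-8-one: the bridging ketone carbon becomes the CO2H on oxepine C2, and the departing allyl unit becomes C4H2–C5H=C6.
- The bicycle comes from a one-pot annulation of a vinylphosphonium C2 unit onto a 4-formyl-oxolan-3-one: oxepine bonds C2–C3 (enolate conjugate addition) and C4–C5 (Wittig) form together.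
- Enabling feature: the carboxyl carbon on C2 can be tied to C6 as a ketone, which folds O1–C2–C(=O)–C6–C7 into an oxolan-3-one whose C2 is an enolisable α-carbon and whose C6 carries C5 as a formyl group.
- Ring order: oxolanone (bought), then cyclohexene plus seven-membered oxacycle (key step), then oxepine by ring cleavage; the C6 quaternary centre from an organocatalytic Michael addition relays its configuration to C2 and is then erased.

Key step: step 8

Assumption: the sense of induction in step 1 is taken by analogy with carbocyclic β-keto esters; if the (S)-adduct forms, the pseudo-enantiomeric cupreidine catalyst is used instead.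

**Step 1**
Reactants: 1 methyl 4-oxooxolane-3-carboxylate; 2 acrolein
Product: 3 methyl (3R)-4-oxo-3-(3-oxopropyl)oxolane-3-carboxylate
Conditions: 9-O-(9-phenanthryl)cupreine (10 mol%), CH2Cl2, −24 °C
Reagents that add atoms: none
Why: Organocatalytic asymmetric Michael addition of a cyclic β-keto ester to acrolein with a bifunctional 6'-hydroxy cinchona catalyst should give the quaternary centre, the catalyst shielding one face of the hydrogen-bonded enol and so setting C3 as (R).

**Step 2**
Reactants: 3; 4 2-(triphenylphosphoranylidene)propanal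
Product: 5 methyl (3R)-3-[(3E)-4-methyl-5-oxopent-3-en-1-yl]-4-oxooxolane-3-carboxylate
Conditions: toluene, 80 °C
Reagents that add atoms: none
Why: The stabilised formyl ylide should olefinate only the aldehyde and give the (E)-2-methyl enal (Wittig reaction), leaving the hindered ketone alone.

**Step 3**
Reactants: 5
Product: 6 methyl (3R)-3-[(3E)-5-hydroxy-4-methylpent-3-en-1-yl]-4-oxooxolane-3-carboxylate
Conditions: LiAlH(O-t-Bu)3, THF, −78 °C
Reagents that add atoms: none
Why: The bulky hydride should reduce the conjugated aldehyde in the 1,2 sense at low temperature while the ketone next to the quaternary centre and the ester survive (chemoselective hydride reduction).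

**Step 4**
Reactants: 6
Product: 7 methyl (3R)-3-[(3E)-5-(tert-butyldimethylsilyloxy)-4-methylpent-3-en-1-yl]-4-oxooxolane-3-carboxylate
Conditions: TBSCl, imidazole, DMF, 0 °C to rt
Reagents that add atoms: tert-butyldimethylsilyl chloride, CC(C)(C)[Si](C)(C)Cl
Why: Silylation of a primary allylic alcohol is routine and the silyl ether tolerates every later basic, hydridic and oxidative step.

**Step 5**
Reactants: 7; 8 2-bromo-1-(morpholin-4-yl)ethan-1-one
Product: 9 methyl (3R)-3-[(3E)-5-(tert-butyldimethylsilyloxy)-4-methylpent-3-en-1-yl]-5-[2-(morpholin-4-yl)-2-oxoethyl]-4-oxooxolane-3-carboxylate (both C5 epimers)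
Conditions: LiN(i-Pr)2, THF, −78 °C; then 8, −78 to −20 °C
Reagents that add atoms: none
Why: C5 is the only enolisable position of the ketone, so one lithium enolate forms and is alkylated by the reactive α-bromo amide (kinetic enolate alkylation); the C5 configuration does not matter because this centre is enolised again in step 8.

**Step 6**
Reactants: 9
Product: 10 2-{(4R)-4-[(3E)-5-(tert-butyldimethylsilyloxy)-4-methylpent-3-en-1-yl]-3-hydroxy-4-(hydroxymethyl)oxolan-2-yl}-1-(morpholin-4-yl)ethan-1-one (mixture at C2 and C3)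
Conditions: LiBH4, THF, MeOH (1 equiv), 0 °C to rt
Reagents that add atoms: none
Why: LiBH4 should reduce the ketone and the methyl ester but not the tertiary amide or the silyl ether (chemoselective borohydride reduction); the diastereomers converge in step 7.

**Step 7**
Reactants: 10
Product: 11 (3S)-3-[(3E)-5-(tert-butyldimethylsilyloxy)-4-methylpent-3-en-1-yl]-5-[2-(morpholin-4-yl)-2-oxoethyl]-4-oxooxolane-3-carbaldehyde (both C5 epimers)
Conditions: Dess–Martin periodinane, CH2Cl2, rt
Reagents that add atoms: none
Why: Dess–Martin oxidation should convert both alcohols under neutral conditions, and the new aldehyde sits on a quaternary carbon and so cannot enolise or epimerise (the descriptor changes from R to S only through priorities).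

**Step 8**
Reactants: 11; 12 vinyltriphenylphosphonium bromide
Product: 14 (1R,5S)-1-[(3E)-5-(tert-butyldimethylsilyloxy)-4-methylpent-3-en-1-yl]-5-[2-(morpholin-4-yl)-2-oxoethyl]-6-oxabicyclo[3.2.1]oct-2-en-8-one, via phosphonium ylide 13 (not isolated)
Conditions: NaH, THF, 0 °C; then 12, 0 to 65 °C
Reagents that add atoms: none
Why: NaH should form the sodium enolate at C5 of 11, which adds to the β-carbon of the vinylphosphonium salt to give ylide 13, and the ylide carbon then olefinates the formyl group on C3 with loss of Ph3P=O. The closest known reaction type is the Schweizer annulation (enolate conjugate addition to vinyltriphenylphosphonium bromide followed by intramolecular Wittig reaction), used for cyclopentenes, cyclohexenes and 2H-chromenes. The cyclohexene ring C1–C2=C3–C4–C5–C8 closes by Wittig C=C formation in a six-membered mode, and because C1 and C5 are already joined through O6–C7 the same event closes the seven-membered oxacycle O6–C7–C1–C2–C3–C4–C5 of the target. The new quaternary centre C5 (oxepine C2) is controlled by the formyl-bearing quaternary centre set in step 1: only the adduct with the phosphonioethyl arm cis to the formyl group can bridge, and the conjugate addition is reversible, so the trans adduct should return to the enolate. The step needs C- over O-alkylation and enolisation at one site only; this is secured because the aldehyde is non-enolisable, the amide CH2 is far less acidic than the α-alkoxy ketone C–H, and the Wittig closure is irreversible.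

**Step 9**
Reactants: 14
Product: 15 (2S)-6-[(3E)-5-(tert-butyldimethylsilyloxy)-4-methylpent-3-en-1-yl]-2-[2-(morpholin-4-yl)-2-oxoethyl]-2,3,4,7-tetrahydrooxepine-2-carboxylic acid
Conditions: KOH, DMSO–H2O (9:1), 25 °C; then aq. HCl to pH 3
Reagents that add atoms: potassium hydroxide, [K+].[OH-]
Why: Hydroxide should add to the strained, non-enolisable bridging ketone and the adduct should cleave the C8–C1 bond toward the allyl anion and not toward the α-alkoxy carbanion (Haller–Bauer-type cleavage), the anion taking its proton at C3 from the adjacent gem-diol OH through a six-membered array, so that the double bond ends at C1=C2 (oxepine C5=C6) and C5 keeps its configuration because none of its other bonds is touched.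

**Step 10**
Reactants: 16 hydroquinone
Product: 17 1,4-bis(methoxymethoxy)benzene
Conditions: MOMCl, i-Pr2NEt, CH2Cl2, 0 °C to rt
Reagents that add atoms: chloromethyl methyl ether, COCCl
Why: Double O-alkylation of the phenol gives the bis-acetal, which both protects the phenols and directs ortho-lithiation.

**Step 11**
Reactants: 15; 17
Product: 19 (2S)-2-{2-[2,5-bis(methoxymethoxy)phenyl]-2-oxoethyl}-6-[(3E)-5-(tert-butyldimethylsilyloxy)-4-methylpent-3-en-1-yl]-2,3,4,7-tetrahydrooxepine-2-carboxylic acid, via aryllithium 18 (not isolated)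
Conditions: 17, n-BuLi, THF, 0 °C; then 15, −78 °C; AcOH quench
Reagents that add atoms: n-butyllithium, [Li]CCCC (its lithium is found in 18 only)
Why: Directed ortho-lithiation gives 18, of which one equivalent deprotonates the acid and a second adds to the morpholine amide to give a chelated tetrahedral adduct that releases the ketone only on quench (Weinreb-type ketone synthesis), and the low temperature should prevent enolisation of the amide; no stereocentre is touched.

**Step 12**
Reactants: 19
Product: 20 (2S)-2-[2-(2,5-dihydroxyphenyl)-2-oxoethyl]-6-[(3E)-5-hydroxy-4-methylpent-3-en-1-yl]-2,3,4,7-tetrahydrooxepine-2-carboxylic acid (target)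
Conditions: 3 M aq. HCl, THF, 35 °C
Reagents that add atoms: none
Why: Aqueous acid should hydrolyse both phenolic MOM acetals and the primary silyl ether (acetal hydrolysis and desilylation) without affecting the tertiary ether, the trisubstituted alkenes or the quaternary centre.

**Compound list**
1 | methyl 4-oxooxolane-3-carboxylate | COC(=O)C1COCC1=O | starting material
2 | acrolein | C=CC=O | starting material
3 | methyl (3R)-4-oxo-3-(3-oxopropyl)oxolane-3-carboxylate | O=CCC[C@@]1(C(=O)OC)COCC1=O | intermediate
4 | 2-(triphenylphosphoranylidene)propanal | CC(C=O)=P(c1ccccc1)(c1ccccc1)c1ccccc1 | starting material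
5 | methyl (3R)-3-[(3E)-4-methyl-5-oxopent-3-en-1-yl]-4-oxooxolane-3-carboxylate | O=C/C(C)=C/CC[C@@]1(C(=O)OC)COCC1=O | intermediate
6 | methyl (3R)-3-[(3E)-5-hydroxy-4-methylpent-3-en-1-yl]-4-oxooxolane-3-carboxylate | OC/C(C)=C/CC[C@@]1(C(=O)OC)COCC1=O | intermediate
7 | methyl (3R)-3-[(3E)-5-(tert-butyldimethylsilyloxy)-4-methylpent-3-en-1-yl]-4-oxooxolane-3-carboxylate | CC(C)(C)[Si](C)(C)OC/C(C)=C/CC[C@@]1(C(=O)OC)COCC1=O | intermediate
8 | 2-bromo-1-(morpholin-4-yl)ethan-1-one | O=C(CBr)N1CCOCC1 | starting material
9 | methyl (3R)-3-[(3E)-5-(tert-butyldimethylsilyloxy)-4-methylpent-3-en-1-yl]-5-[2-(morpholin-4-yl)-2-oxoethyl]-4-oxooxolane-3-carboxylate, both C5 epimers | CC(C)(C)[Si](C)(C)OC/C(C)=C/CC[C@@]1(C(=O)OC)COC(CC(=O)N2CCOCC2)C1=O | intermediate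
10 | 2-{(4R)-4-[(3E)-5-(tert-butyldimethylsilyloxy)-4-methylpent-3-en-1-yl]-3-hydroxy-4-(hydroxymethyl)oxolan-2-yl}-1-(morpholin-4-yl)ethan-1-one, mixture at C2 and C3 | CC(C)(C)[Si](C)(C)OC/C(C)=C/CC[C@@]1(CO)COC(CC(=O)N2CCOCC2)C1O | intermediate
11 | (3S)-3-[(3E)-5-(tert-butyldimethylsilyloxy)-4-methylpent-3-en-1-yl]-5-[2-(morpholin-4-yl)-2-oxoethyl]-4-oxooxolane-3-carbaldehyde, both C5 epimers | CC(C)(C)[Si](C)(C)OC/C(C)=C/CC[C@@]1(C=O)COC(CC(=O)N2CCOCC2)C1=O | intermediate
12 | vinyltriphenylphosphonium bromide | C=C[P+](c1ccccc1)(c1ccccc1)c1ccccc1.[Br-] | starting material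
13 | phosphonium ylide: (3S,5R)-11 carrying at C5 a 2-(triphenylphosphoranylidene)ethyl group cis to the formyl group | CC(C)(C)[Si](C)(C)OC/C(C)=C/CC[C@@]1(C=O)CO[C@](CC(=O)N2CCOCC2)(C[CH-][P+](c2ccccc2)(c2ccccc2)c2ccccc2)C1=O | intermediate (not isolated)
14 | (1R,5S)-1-[(3E)-5-(tert-butyldimethylsilyloxy)-4-methylpent-3-en-1-yl]-5-[2-(morpholin-4-yl)-2-oxoethyl]-6-oxabicyclo[3.2.1]oct-2-en-8-one | CC(C)(C)[Si](C)(C)OC/C(C)=C/CC[C@]12CO[C@](CC(=O)N3CCOCC3)(CC=C1)C2=O | intermediate
15 | (2S)-6-[(3E)-5-(tert-butyldimethylsilyloxy)-4-methylpent-3-en-1-yl]-2-[2-(morpholin-4-yl)-2-oxoethyl]-2,3,4,7-tetrahydrooxepine-2-carboxylic acid | CC(C)(C)[Si](C)(C)OC/C(C)=C/CCC1=CCC[C@](CC(=O)N2CCOCC2)(C(=O)O)OC1 | intermediate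
16 | hydroquinone | Oc1ccc(O)cc1 | starting material
17 | 1,4-bis(methoxymethoxy)benzene | COCOc1ccc(OCOC)cc1 | intermediate
18 | [2,5-bis(methoxymethoxy)phenyl]lithium | COCOc1ccc(OCOC)c([Li])c1 | intermediate (not isolated)
19 | (2S)-2-{2-[2,5-bis(methoxymethoxy)phenyl]-2-oxoethyl}-6-[(3E)-5-(tert-butyldimethylsilyloxy)-4-methylpent-3-en-1-yl]-2,3,4,7-tetrahydrooxepine-2-carboxylic acid | CC(C)(C)[Si](C)(C)OC/C(C)=C/CCC1=CCC[C@](CC(=O)c2cc(OCOC)ccc2OCOC)(C(=O)O)OC1 | intermediate
20 | (2S)-2-[2-(2,5-dihydroxyphenyl)-2-oxoethyl]-6-[(3E)-5-hydroxy-4-methylpent-3-en-1-yl]-2,3,4,7-tetrahydrooxepine-2-carboxylic acid | C/C(=C\CCC1=CCC[C@](CC(=O)c2cc(O)ccc2O)(C(=O)O)OC1)CO | target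

**Step count and risks**
Total step count: 12. Longest linear sequence: 11 (steps 1 to 9, 11 and 12).

Most likely to fail, first: step 9. The hydroxide adduct may not expel the allyl anion, the anion may take its proton at the other terminus and leave the double bond at oxepine C4=C5, or the amide may hydrolyse first. The fallback sets out from 11 and comes back at 15. Conjugate addition of the sodium enolate of 11 to phenyl vinyl sulfone, followed by aldol closure of the α-sulfonyl carbanion onto the formyl group, should give the bicyclic hydroxy sulfone F1. MsCl and Et3N convert it into the mesylate F2. LiOH in aqueous THF should then trigger a Grob-type fragmentation (hydroxide on the ketone, C8–C1 cleavage, loss of mesylate) to the allylic sulfone acid F3, so that a sulfonate and not an allyl anion is the leaving group and the alkene position is fixed by the mechanism. Pd(PPh3)4 with NaBH4 removes the sulfonyl group, with hydride delivery to the less substituted allyl terminus, and gives 15.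

Second: step 8. The base may cause intermolecular aldol reaction or deformylation of the β-keto aldehyde, or the hindered ylide may close too slowly. The fallback sets out from 11 and comes back at 14. Methylenation of the aldehyde with Ph3P=CH2 in THF at −78 °C should give the vinyl ketone F4. LiN(i-Pr)2 and allyl bromide give the C2-allyl compound F5, of which the isomer with allyl cis to vinyl is used. Ring-closing metathesis with the second-generation Grubbs catalyst RuCl2(=CHPh)(H2IMes)(PCy3) closes the cyclohexene and gives 14.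

Third: step 3. The ring ketone may be reduced along with the aldehyde. The fallback sets out from 5 and comes back at 7. NaBH4 in MeOH at 0 °C reduces both carbonyl groups to the diol F6. One equivalent of TBSCl with imidazole silylates only the primary allylic alcohol and gives the hydroxy silyl ether F7. Dess–Martin oxidation restores the ketone and gives 7.

**Further compounds**
F1 | step 9 | (1S,5R)-1-[(3E)-5-(tert-butyldimethylsilyloxy)-4-methylpent-3-en-1-yl]-2-hydroxy-5-[2-(morpholin-4-yl)-2-oxoethyl]-3-(phenylsulfonyl)-6-oxabicyclo[3.2.1]octan-8-one, bridgeheads arranged as in 14, mixture at C2 and C3 | CC(C)(C)[Si](C)(C)OC/C(C)=C/CC[C@]12CO[C@](CC(=O)N3CCOCC3)(CC(C1O)S(=O)(=O)c1ccccc1)C2=O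
F2 | step 9 | methanesulfonate of F1 at the C2 hydroxyl | CC(C)(C)[Si](C)(C)OC/C(C)=C/CC[C@]12CO[C@](CC(=O)N3CCOCC3)(CC(C1OS(C)(=O)=O)S(=O)(=O)c1ccccc1)C2=O
F3 | step 9 | (2R)-6-[(3E)-5-(tert-butyldimethylsilyloxy)-4-methylpent-3-en-1-yl]-2-[2-(morpholin-4-yl)-2-oxoethyl]-4-(phenylsulfonyl)-2,3,4,7-tetrahydrooxepine-2-carboxylic acid, C2 arranged as in 15, both C4 epimers | CC(C)(C)[Si](C)(C)OC/C(C)=C/CCC1=CC(S(=O)(=O)c2ccccc2)C[C@](CC(=O)N2CCOCC2)(C(=O)O)OC1
F4 | step 8 | 2-{(4R)-4-ethenyl-4-[(3E)-5-(tert-butyldimethylsilyloxy)-4-methylpent-3-en-1-yl]-3-oxooxolan-2-yl}-1-(morpholin-4-yl)ethan-1-one, both C2 epimers | CC(C)(C)[Si](C)(C)OC/C(C)=C/CC[C@@]1(C=C)COC(CC(=O)N2CCOCC2)C1=O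
F5 | step 8 | 2-{(2S,4R)-4-ethenyl-4-[(3E)-5-(tert-butyldimethylsilyloxy)-4-methylpent-3-en-1-yl]-3-oxo-2-(prop-2-en-1-yl)oxolan-2-yl}-1-(morpholin-4-yl)ethan-1-one | CC(C)(C)[Si](C)(C)OC/C(C)=C/CC[C@@]1(C=C)CO[C@](CC(=O)N2CCOCC2)(CC=C)C1=O
F6 | step 3 | methyl (3R)-4-hydroxy-3-[(3E)-5-hydroxy-4-methylpent-3-en-1-yl]oxolane-3-carboxylate, both C4 epimers | OC/C(C)=C/CC[C@@]1(C(=O)OC)COCC1O
F7 | step 3 | methyl (3R)-3-[(3E)-5-(tert-butyldimethylsilyloxy)-4-methylpent-3-en-1-yl]-4-hydroxyoxolane-3-carboxylate, both C4 epimers | CC(C)(C)[Si](C)(C)OC/C(C)=C/CC[C@@]1(C(=O)OC)COCC1O
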